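**Retrosynthetic overview**

1. Target ⇐ fluoride removal of three aryl silyl groups ⇐ O-acetylation ⇐ tris-silylated (3S,6E)-1,7-diarylhept-6-en-3-ol.
2. Key disconnection C5–C6 (allylic CH2 to olefinic CH): (E)-2-(4-silyloxyphenyl)ethenyllithium (C6, C7, ring B) + (R)-2-[2-(3,4-disilyloxyphenyl)ethyl]oxetane (C1–C5, ring A), joined by BF3-assisted SN2 opening at the oxetane CH2.
3. Enabling feature: the oxygen on C3 and carbon C5 are 1,3-related, so O, C3, C4 and C5 can be tied into a temporary four-membered oxetane ring. This ring masks the C3 hydroxyl, makes C5 a strain-activated electrophile and carries the C3 configuration; the key step opens it again.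
4. Oxetane ⇐ (R)-1,3-diol ⇐ Noyori hydrogenation of a β-keto ester ⇐ 3-(3,4-dihydroxyphenyl)propanoic acid + malonate half-ester; alkenyl iodide ⇐ Takai olefination of 4-(tert-butyldimethylsilyloxy)benzaldehyde.
5. Ring order: both benzene rings are bought intact; the only ring made is the temporary oxetane (step 5), opened in step 7.

Key step: step 7

Assumption: the chain is numbered C1 (benzylic carbon on the catechol ring) to C7 (olefinic carbon on the 4-hydroxyphenyl ring); by CIP analysis the target is the (3S,6E) isomer; operations run in one flask are counted as one step.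

**Route**

Step 1
Reactants: 1 3-(3,4-dihydroxyphenyl)propanoic acid
Product: 3 3-[3,4-bis(triisopropylsilyloxy)phenyl]propanoic acid, via silyl ester 2 (not isolated)
Conditions: TIPSCl (3.5 equiv), imidazole, DMF, rt→40 °C; then AcOH/THF/H2O, rt
Reagents that add atoms: triisopropylsilyl chloride, CC(C)[Si](Cl)(C(C)C)C(C)C
Why: Standard imidazole-mediated silylation of both phenols and the acid, followed by selective hydrolysis of the silyl ester, which is far more labile to mild aqueous acid than the aryl silyl ethers.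

Step 2
Reactants: 3 3-[3,4-bis(triisopropylsilyloxy)phenyl]propanoic acid
Product: 6 methyl 5-[3,4-bis(triisopropylsilyloxy)phenyl]-3-oxopentanoate, via acyl imidazolide 4 (not isolated), via acylmalonic half-ester 5 (not isolated)
Conditions: CDI, THF, rt; then KO2CCH2CO2Me, MgCl2, Et3N, MeCN, rt; 1 M HCl work-up
Reagents that add atoms: potassium methyl malonate, [K+].[O-]C(=O)CC(=O)OC
Why: Masamune–Brooks chain extension, in which the acyl imidazolide C-acylates the magnesium enolate of the malonate half-ester and the acylmalonic acid freed on acidification loses CO2 to give the β-keto ester.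

Step 3
Reactants: 6 methyl 5-[3,4-bis(triisopropylsilyloxy)phenyl]-3-oxopentanoate
Product: 7 methyl (3R)-5-[3,4-bis(triisopropylsilyloxy)phenyl]-3-hydroxypentanoate
Conditions: H2 (10 atm), RuCl2[(R)-BINAP] (0.5 mol%), MeOH, 50 °C
Reagents that add atoms: none
Why: Noyori asymmetric hydrogenation, in which the β-keto ester chelates the divalent ruthenium hydride and the (R)-BINAP ligand directs hydride delivery to one carbonyl face, which by the established sense for alkyl β-keto esters should set the 3R carbinol center.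

Step 4
Reactants: 7 methyl (3R)-5-[3,4-bis(triisopropylsilyloxy)phenyl]-3-hydroxypentanoate
Product: 8 (3R)-5-[3,4-bis(triisopropylsilyloxy)phenyl]pentane-1,3-diol
Conditions: LiBH4, THF, MeOH (1 equiv), 0 °C→rt
Reagents that add atoms: none
Why: Hydroxyl-assisted borohydride reduction of the ester to the primary alcohol, which leaves the stereocenter and the aryl silyl ethers untouched.

Step 5
Reactants: 8 (3R)-5-[3,4-bis(triisopropylsilyloxy)phenyl]pentane-1,3-diol
Product: 10 (2R)-2-{2-[3,4-bis(triisopropylsilyloxy)phenyl]ethyl}oxetane, via primary monotosylate 9 (not isolated)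
Conditions: n-BuLi (1.0 equiv), THF, 0 °C; TsCl (1.0 equiv), 0 °C; n-BuLi (1.05 equiv), 0→60 °C
Reagents that add atoms: none
Why: One-pot intramolecular Williamson etherification, in which the less hindered primary alkoxide is sulfonylated first and the secondary lithium alkoxide then closes the four-membered ring by 4-exo-tet SN2 displacement at the primary carbon, so that no bond at the stereocenter is broken and its R configuration is retained.

Step 6
Reactants: 11 4-(tert-butyldimethylsilyloxy)benzaldehyde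
Product: 12 tert-butyl{4-[(E)-2-iodoethenyl]phenoxy}dimethylsilane
Conditions: CrCl2 (6 equiv), CHI3 (2 equiv), THF, 0 °C→rt, dark
Reagents that add atoms: iodoform, IC(I)I
Why: Takai olefination, in which the geminal dichromium reagent formed from CHI3 and divalent chromium adds to the aldehyde and the β-oxido organochromium intermediate eliminates through the less crowded arrangement to give the E alkenyl iodide.

Step 7
Reactants: 12 tert-butyl{4-[(E)-2-iodoethenyl]phenoxy}dimethylsilane; 10 (2R)-2-{2-[3,4-bis(triisopropylsilyloxy)phenyl]ethyl}oxetane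
Product: 15 (3S,6E)-1-[3,4-bis(triisopropylsilyloxy)phenyl]-7-[4-(tert-butyldimethylsilyloxy)phenyl]hept-6-en-3-ol, via alkenyllithium 13 (not isolated), via lithium alkoxytrifluoroborate 14 (not isolated)
Conditions: 12 (2.2 equiv), t-BuLi (4.4 equiv), Et2O, −78 °C; 10 in THF, then BF3·OEt2 (2.2 equiv, dropwise), −78 °C; aq. NaHCO3
Reagents that add atoms: none
Why: Iodine–lithium exchange of 12 with two equivalents of t-BuLi should give the configurationally stable (E)-alkenyllithium 13 with retention, BF3 then binds the ring oxygen of 10, and 13 attacks the unsubstituted ring carbon (oxetane C4, the future C5) in an SN2 process driven by release of about 106 kJ/mol of ring strain, which forms the C5–C6 bond and frees the C3 oxygen as alkoxytrifluoroborate 14, hydrolysed to 15 on work-up. The closest known reaction type is the BF3-promoted ring opening of oxetanes and epoxides by alkyl-, alkenyl- and alkynyllithium reagents at −78 °C. No ring is closed; the only ring event is the SN2 opening of the four-membered ring with its oxygen as leaving group. No new stereocenter is formed: the C–O bond at oxetane C2 is never broken, so its configuration is carried unchanged into C3 of 15, the descriptor changing from R to S only because the CIP ranks of the two carbon chains are exchanged. The step needs regioselectivity (attack at C4, not C2, of the oxetane) and retention of the E geometry; the first is secured by the steric difference between the ring CH2 and the alkyl-substituted ring CH under SN2 control, the second by making and using 13 at −78 °C, where alkenyllithiums do not isomerise. In one operation the step should thus deliver the whole diarylheptanoid chain, the E olefin and the free, correctly configured C3 hydroxyl from two fragments of about half the size.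

Step 8
Reactants: 15 (3S,6E)-1-[3,4-bis(triisopropylsilyloxy)phenyl]-7-[4-(tert-butyldimethylsilyloxy)phenyl]hept-6-en-3-ol
Product: 16 (3S,6E)-1-[3,4-bis(triisopropylsilyloxy)phenyl]-7-[4-(tert-butyldimethylsilyloxy)phenyl]hept-6-en-3-yl acetate
Conditions: Ac2O, pyridine, DMAP (cat.), CH2Cl2, 0 °C→rt
Reagents that add atoms: acetic anhydride, CC(=O)OC(C)=O
Why: DMAP-catalysed acylation of the secondary alcohol, which breaks no bond at the stereocenter and leaves the aryl silyl ethers and the olefin untouched.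

Step 9
Reactants: 16 (3S,6E)-1-[3,4-bis(triisopropylsilyloxy)phenyl]-7-[4-(tert-butyldimethylsilyloxy)phenyl]hept-6-en-3-yl acetate
Product: 17 (3S,6E)-1-(3,4-dihydroxyphenyl)-7-(4-hydroxyphenyl)hept-6-en-3-yl acetate
Conditions: TBAF (3.3 equiv), AcOH (3.6 equiv), THF, 0 °C→rt, argon
Reagents that add atoms: none
Why: Fluoride-induced cleavage of the three aryl silyl ethers, buffered with acetic acid so that each phenoxide is protonated at once and neither acetyl transfer from the alkyl acetate nor oxidation of the catechol is promoted.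

**Compound list**

1 | 3-(3,4-dihydroxyphenyl)propanoic acid | OC(=O)CCc1ccc(O)c(O)c1 | starting material
2 | triisopropylsilyl 3-[3,4-bis(triisopropylsilyloxy)phenyl]propanoate | CC(C)[Si](C(C)C)(C(C)C)OC(=O)CCc1ccc(O[Si](C(C)C)(C(C)C)C(C)C)c(O[Si](C(C)C)(C(C)C)C(C)C)c1 | intermediate
3 | 3-[3,4-bis(triisopropylsilyloxy)phenyl]propanoic acid | OC(=O)CCc1ccc(O[Si](C(C)C)(C(C)C)C(C)C)c(O[Si](C(C)C)(C(C)C)C(C)C)c1 | intermediate
4 | 1-{3-[3,4-bis(triisopropylsilyloxy)phenyl]propanoyl}imidazole | O=C(CCc1ccc(O[Si](C(C)C)(C(C)C)C(C)C)c(O[Si](C(C)C)(C(C)C)C(C)C)c1)n1ccnc1 | intermediate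
5 | 5-[3,4-bis(triisopropylsilyloxy)phenyl]-2-(methoxycarbonyl)-3-oxopentanoic acid | COC(=O)C(C(=O)O)C(=O)CCc1ccc(O[Si](C(C)C)(C(C)C)C(C)C)c(O[Si](C(C)C)(C(C)C)C(C)C)c1 | intermediate
6 | methyl 5-[3,4-bis(triisopropylsilyloxy)phenyl]-3-oxopentanoate | COC(=O)CC(=O)CCc1ccc(O[Si](C(C)C)(C(C)C)C(C)C)c(O[Si](C(C)C)(C(C)C)C(C)C)c1 | intermediate
7 | methyl (3R)-5-[3,4-bis(triisopropylsilyloxy)phenyl]-3-hydroxypentanoate | COC(=O)C[C@H](O)CCc1ccc(O[Si](C(C)C)(C(C)C)C(C)C)c(O[Si](C(C)C)(C(C)C)C(C)C)c1 | intermediate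
8 | (3R)-5-[3,4-bis(triisopropylsilyloxy)phenyl]pentane-1,3-diol | OCC[C@H](O)CCc1ccc(O[Si](C(C)C)(C(C)C)C(C)C)c(O[Si](C(C)C)(C(C)C)C(C)C)c1 | intermediate
9 | (3R)-5-[3,4-bis(triisopropylsilyloxy)phenyl]-3-hydroxypentyl 4-methylbenzenesulfonate | Cc1ccc(cc1)S(=O)(=O)OCC[C@H](O)CCc1ccc(O[Si](C(C)C)(C(C)C)C(C)C)c(O[Si](C(C)C)(C(C)C)C(C)C)c1 | intermediate
10 | (2R)-2-{2-[3,4-bis(triisopropylsilyloxy)phenyl]ethyl}oxetane | O1CC[C@H]1CCc2ccc(O[Si](C(C)C)(C(C)C)C(C)C)c(O[Si](C(C)C)(C(C)C)C(C)C)c2 | intermediate
11 | 4-(tert-butyldimethylsilyloxy)benzaldehyde | O=Cc1ccc(O[Si](C)(C)C(C)(C)C)cc1 | starting material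
12 | tert-butyl{4-[(E)-2-iodoethenyl]phenoxy}dimethylsilane | I/C=C/c1ccc(O[Si](C)(C)C(C)(C)C)cc1 | intermediate
13 | {(E)-2-[4-(tert-butyldimethylsilyloxy)phenyl]ethenyl}lithium | [Li]/C=C/c1ccc(O[Si](C)(C)C(C)(C)C)cc1 | intermediate
14 | lithium trifluoro{[(3S,6E)-1-[3,4-bis(triisopropylsilyloxy)phenyl]-7-[4-(tert-butyldimethylsilyloxy)phenyl]hept-6-en-3-yl]oxy}borate | [Li+].F[B-](F)(F)O[C@@H](CC/C=C/c1ccc(O[Si](C)(C)C(C)(C)C)cc1)CCc1ccc(O[Si](C(C)C)(C(C)C)C(C)C)c(O[Si](C(C)C)(C(C)C)C(C)C)c1 | intermediate
15 | (3S,6E)-1-[3,4-bis(triisopropylsilyloxy)phenyl]-7-[4-(tert-butyldimethylsilyloxy)phenyl]hept-6-en-3-ol | O[C@@H](CC/C=C/c1ccc(O[Si](C)(C)C(C)(C)C)cc1)CCc1ccc(O[Si](C(C)C)(C(C)C)C(C)C)c(O[Si](C(C)C)(C(C)C)C(C)C)c1 | intermediate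
16 | (3S,6E)-1-[3,4-bis(triisopropylsilyloxy)phenyl]-7-[4-(tert-butyldimethylsilyloxy)phenyl]hept-6-en-3-yl acetate | CC(=O)O[C@@H](CC/C=C/c1ccc(O[Si](C)(C)C(C)(C)C)cc1)CCc1ccc(O[Si](C(C)C)(C(C)C)C(C)C)c(O[Si](C(C)C)(C(C)C)C(C)C)c1 | intermediate
17 | (3S,6E)-1-(3,4-dihydroxyphenyl)-7-(4-hydroxyphenyl)hept-6-en-3-yl acetate | CC(=O)O[C@@H](CC/C=C/c1ccc(O)cc1)CCc1ccc(O)c(O)c1 | target

**Step count and risks**

Total step count: 9. Longest linear sequence: 8 (steps 1–5, 7, 8, 9).

Steps most likely to fail:

Step 7. The alkenyl group may pass from lithium to boron before ring opening, giving an unreactive alkenylborate, or the Lewis acid may oligomerise the activated oxetane. The fallback reverses the polarity of the same bond formation; it sets out from diol 8 and comes back at acetate 16. Primary-selective iodination of 8 (I2, PPh3, imidazole, CH2Cl2, 0 °C) should give (3R)-5-[3,4-bis(triisopropylsilyloxy)phenyl]-1-iodopentan-3-ol F1. Acetylation (Ac2O, pyridine, DMAP) should give (3R)-5-[3,4-bis(triisopropylsilyloxy)phenyl]-1-iodopentan-3-yl acetate F2. Zinc insertion (Zn dust, LiCl, THF, 25–40 °C) should give {(3R)-3-acetoxy-5-[3,4-bis(triisopropylsilyloxy)phenyl]pentyl}zinc iodide F3, which is not isolated but coupled with alkenyl iodide 12 in a Negishi reaction (Pd(PPh3)4, a zerovalent palladium catalyst, THF, rt→50 °C). This forms the C5–C6 bond with retention of the E geometry and arrives at 16.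

Step 5. Sulfonylation may occur at the secondary instead of the primary hydroxyl, so that ring closure runs with inversion and erodes the enantiomeric purity, and closure of the four-membered ring may be slow enough for elimination of the tosylate to compete. The fallback replaces the strained ring by an open-chain electrophile; it sets out from diol 8 and comes back at alcohol 15. Diol 8 is monotosylated at the primary hydroxyl (TsCl, pyridine, 0 °C) and the tosylate 9 is isolated. Silylation of the secondary hydroxyl (TESCl, imidazole, DMF) should give (3R)-5-[3,4-bis(triisopropylsilyloxy)phenyl]-3-(triethylsilyloxy)pentyl 4-methylbenzenesulfonate F4. Alkenyllithium 13 (two equivalents, from 12 and t-BuLi) and CuI in Et2O at −40 °C should give lithium bis{(E)-2-[4-(tert-butyldimethylsilyloxy)phenyl]ethenyl}cuprate F5, which displaces the primary tosylate (−40→0 °C). The product should be {[(3S,6E)-1-[3,4-bis(triisopropylsilyloxy)phenyl]-7-[4-(tert-butyldimethylsilyloxy)phenyl]hept-6-en-3-yl]oxy}triethylsilane F6. PPTS in MeOH/CH2Cl2 at 0 °C should then remove the alkyl triethylsilyl ether selectively, the aryl silyl ethers being stable to mild acid, and arrive at 15.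

Step 9. The secondary acetate may transfer its acetyl group to a liberated phenoxide or be lost under the fluoride conditions, and the free catechol may oxidise in air during work-up. The fallback changes the protecting-group logic from late desilylation to selective deacetylation; it sets out from alcohol 15 and comes back at target 17. Desilylation of 15 (TBAF, AcOH, THF) should give (3S,6E)-1-(3,4-dihydroxyphenyl)-7-(4-hydroxyphenyl)hept-6-en-3-ol F7. Peracetylation (Ac2O, pyridine, DMAP) should give (3S,6E)-1-(3,4-diacetoxyphenyl)-7-(4-acetoxyphenyl)hept-6-en-3-yl acetate F8. Aminolysis with pyrrolidine (3.3 equiv, CH2Cl2, 0 °C) should cleave the three aryl acetates, which react far faster than the secondary alkyl acetate, and arrive at 17.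

**Further compounds**

F1 | step 7 | (3R)-5-[3,4-bis(triisopropylsilyloxy)phenyl]-1-iodopentan-3-ol | ICC[C@H](O)CCc1ccc(O[Si](C(C)C)(C(C)C)C(C)C)c(O[Si](C(C)C)(C(C)C)C(C)C)c1
F2 | step 7 | (3R)-5-[3,4-bis(triisopropylsilyloxy)phenyl]-1-iodopentan-3-yl acetate | ICC[C@H](OC(C)=O)CCc1ccc(O[Si](C(C)C)(C(C)C)C(C)C)c(O[Si](C(C)C)(C(C)C)C(C)C)c1
F3 | step 7 | {(3R)-3-acetoxy-5-[3,4-bis(triisopropylsilyloxy)phenyl]pentyl}zinc iodide | I[Zn]CC[C@H](OC(C)=O)CCc1ccc(O[Si](C(C)C)(C(C)C)C(C)C)c(O[Si](C(C)C)(C(C)C)C(C)C)c1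
F4 | step 5 | (3R)-5-[3,4-bis(triisopropylsilyloxy)phenyl]-3-(triethylsilyloxy)pentyl 4-methylbenzenesulfonate | Cc1ccc(cc1)S(=O)(=O)OCC[C@H](O[Si](CC)(CC)CC)CCc1ccc(O[Si](C(C)C)(C(C)C)C(C)C)c(O[Si](C(C)C)(C(C)C)C(C)C)c1
F5 | step 5 | lithium bis{(E)-2-[4-(tert-butyldimethylsilyloxy)phenyl]ethenyl}cuprate | [Li+].CC(C)(C)[Si](C)(C)Oc1ccc(/C=C/[Cu-]/C=C/c2ccc(O[Si](C)(C)C(C)(C)C)cc2)cc1
F6 | step 5 | {[(3S,6E)-1-[3,4-bis(triisopropylsilyloxy)phenyl]-7-[4-(tert-butyldimethylsilyloxy)phenyl]hept-6-en-3-yl]oxy}triethylsilane | CC[Si](CC)(CC)O[C@@H](CC/C=C/c1ccc(O[Si](C)(C)C(C)(C)C)cc1)CCc1ccc(O[Si](C(C)C)(C(C)C)C(C)C)c(O[Si](C(C)C)(C(C)C)C(C)C)c1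
F7 | step 9 | (3S,6E)-1-(3,4-dihydroxyphenyl)-7-(4-hydroxyphenyl)hept-6-en-3-ol | O[C@@H](CC/C=C/c1ccc(O)cc1)CCc1ccc(O)c(O)c1
F8 | step 9 | (3S,6E)-1-(3,4-diacetoxyphenyl)-7-(4-acetoxyphenyl)hept-6-en-3-yl acetate | CC(=O)O[C@@H](CC/C=C/c1ccc(OC(C)=O)cc1)CCc1ccc(OC(C)=O)c(OC(C)=O)c1
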